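The chromanone is disconnected at O1–C8a and C4–C4a. Ring A carries the ring oxygen at C8a and the ketone carbon at C4a on adjacent carbons, with the C5 oxygen flanking C4a: the pattern left by nucleophile addition and electrophile capture on a 3-alkoxyaryne. In one operation the primary alkoxide of an enantiopure β-hydroxy ester adds to 5-methoxy-3-(methoxymethoxy)benzyne and the aryl anion so formed acylates itself on the methyl ester, closing ring C. The precursor is a methyl (S)-2-aryl-3-hydroxy-2-(methoxymethoxy)propanoate whose quaternary carbinol carbon, C3 of the target, is set beforehand by copper-catalysed desymmetrising benzoylation of a 2-arylglycerol.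

Key step: step 14

Remarks on the chemistry:
- 4-Bromo-3-methoxyphenol is taken as a commercial starting material, because it already differentiates the two oxygens of ring B (the pendant aryl ring).
- The tertiary oxygen at the future C3 is carried as a methoxymethyl ether and not as a silyl ether: a silyl group there would migrate to the neighbouring primary alkoxide or be cleaved by fluoride in step 14. All three MOM groups then fall together in the last step.
- The target is (3S). The descriptor of the quaternary centre changes from R (monobenzoate) to S (acid and later) only because the substituent priorities change.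

Step 1
Reactants: 1 5-methoxyresorcinol
Product: 2 3-methoxy-5-(methoxymethoxy)phenol
Conditions: NaH (1.0 equiv), MOMCl (1.0 equiv), DMF, 0 °C to rt; bis-ether removed and 1 recovered by chromatography
Reagents that add atoms: chloromethyl methyl ether (MOMCl), COCCl
Why: Williamson-type O-alkylation of the monophenoxide of a symmetric diol, so that only the degree and not the site of alkylation has to be controlled and unreacted 1 can be recycled.

Step 2
Reactants: 2 3-methoxy-5-(methoxymethoxy)phenol
Product: 3 3-methoxy-5-(methoxymethoxy)phenyl N-isopropylcarbamate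
Conditions: i-PrNCO (1.5 equiv), Et3N (0.2 equiv), CH2Cl2, rt
Reagents that add atoms: isopropyl isocyanate, CC(C)N=C=O
Why: base-catalysed addition of the phenol to an isocyanate (carbamoylation) installs a directing group for ortho-metalation that can later be removed under mild base.

Step 3
Reactants: 3 3-methoxy-5-(methoxymethoxy)phenyl N-isopropylcarbamate
Product: 7 5-methoxy-3-(methoxymethoxy)-2-(trimethylsilyl)phenyl N-isopropylcarbamate, via N-silyl carbamate 4 (not isolated), via aryllithium 5 (not isolated), via N-silyl C-silyl carbamate 6 (not isolated)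
Conditions: TBSOTf (1.1 equiv), TMEDA (1.1 equiv), Et2O, 0 °C to rt; n-BuLi (2.0 equiv), TMEDA (2.0 equiv), −78 °C; TMSCl (3.5 equiv), −78 °C to rt; cold aq. NaHSO4 work-up
Reagents that add atoms: chlorotrimethylsilane, C[Si](C)(C)Cl
Why: directed ortho-metalation of the in situ N-silylated aryl carbamate followed by silyl quench, with lithiation expected between the carbamate and the chelating OMOM group in preference to the methoxy-flanked side, the N-silyl group being lost on work-up.

Step 4
Reactants: 7 5-methoxy-3-(methoxymethoxy)-2-(trimethylsilyl)phenyl N-isopropylcarbamate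
Product: 9 5-methoxy-3-(methoxymethoxy)-2-(trimethylsilyl)phenyl trifluoromethanesulfonate, via silylphenol 8 (not isolated)
Conditions: Et2NH (1.5 equiv), DBU (1.5 equiv), MeCN, 40 °C; then PhNTf2 (1.5 equiv), rt
Reagents that add atoms: N-phenylbis(trifluoromethanesulfonimide), O=S(=O)(N(c1ccccc1)S(=O)(=O)C(F)(F)F)C(F)(F)F
Why: E1cB cleavage of the N–H carbamate (the isocyanate is trapped by Et2NH as a urea) and O-triflation of the phenoxide in the same flask, under non-acidic conditions that spare the electron-rich C–Si bond and the MOM ether.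

Step 5
Reactants: 10 4-bromo-3-methoxyphenol
Product: 11 1-bromo-2-methoxy-4-(methoxymethoxy)benzene
Conditions: NaH (1.1 equiv), MOMCl (1.2 equiv), THF/DMF, 0 °C to rt
Reagents that add atoms: chloromethyl methyl ether (MOMCl), COCCl
Why: Williamson O-alkylation of the phenoxide protects the future 4'-hydroxyl as the same acetal used elsewhere in the route.

Step 6
Reactants: 11 1-bromo-2-methoxy-4-(methoxymethoxy)benzene; 12 2,2-dimethyl-1,3-dioxan-5-one
Product: 14 5-[2-methoxy-4-(methoxymethoxy)phenyl]-2,2-dimethyl-1,3-dioxan-5-ol, via aryllithium 13 (not isolated)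
Conditions: n-BuLi (1.05 equiv), THF, −78 °C; 12 (1.2 equiv), −78 to 0 °C; aq. NH4Cl
Reagents that add atoms: none
Why: bromine–lithium exchange is faster than MOM-directed deprotonation at −78 °C, and 1,2-addition of the aryllithium to the symmetric ketone gives the achiral tertiary carbinol.

Step 7
Reactants: 14 5-[2-methoxy-4-(methoxymethoxy)phenyl]-2,2-dimethyl-1,3-dioxan-5-ol; 15 prenyl bromide (1-bromo-3-methylbut-2-ene)
Product: 17 5-[2-methoxy-4-(methoxymethoxy)-3-(3-methylbut-2-en-1-yl)phenyl]-2,2-dimethyl-1,3-dioxan-5-ol, via dilithio species 16 (not isolated)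
Conditions: n-BuLi (2.2 equiv), THF, 0 °C; CuBr·SMe2 (0.2 equiv), −78 °C; 15 (1.2 equiv), −78 °C to rt; aq. NH4Cl
Reagents that add atoms: none
Why: directed ortho-metalation of the lithium alkoxide at the only ring position flanked by two ether oxygens (between OMe and OMOM), then copper-catalysed SN2 allylation, the hindered tertiary lithium alkoxide being expected to stay unalkylated at low temperature.

Step 8
Reactants: 17 5-[2-methoxy-4-(methoxymethoxy)-3-(3-methylbut-2-en-1-yl)phenyl]-2,2-dimethyl-1,3-dioxan-5-ol
Product: 18 2-[2-methoxy-4-(methoxymethoxy)-3-(3-methylbut-2-en-1-yl)phenyl]propane-1,2,3-triol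
Conditions: PPTS (0.1 equiv), MeOH, rt
Reagents that add atoms: none
Why: acid-catalysed transketalisation cleaves the six-membered acetonide much faster than the aryl MOM ether, and the two β-oxygens disfavour ionisation of the benzylic carbinol.

Step 9
Reactants: 18 2-[2-methoxy-4-(methoxymethoxy)-3-(3-methylbut-2-en-1-yl)phenyl]propane-1,2,3-triol
Product: 19 (2R)-2,3-dihydroxy-2-[2-methoxy-4-(methoxymethoxy)-3-(3-methylbut-2-en-1-yl)phenyl]propyl benzoate
Conditions: CuCl2 (10 mol%), 2,2'-(propane-2,2-diyl)bis[(4R)-4-phenyl-4,5-dihydrooxazole] (10 mol%), BzCl (1.1 equiv), Et3N (1.2 equiv), THF, 0 °C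
Reagents that add atoms: benzoyl chloride, O=C(Cl)c1ccccc1
Why: copper–bis(oxazoline)-catalysed enantioselective desymmetrising monobenzoylation of a 2-substituted glycerol, in which the chiral divalent copper complex is expected to chelate the tertiary and one primary hydroxyl and so select one of the two enantiotopic CH2OH arms, setting the only stereocentre under catalyst control (the ligand antipode that gives the R product is to be confirmed in a first run, both being available).

Step 10
Reactants: 19 (2R)-2,3-dihydroxy-2-[2-methoxy-4-(methoxymethoxy)-3-(3-methylbut-2-en-1-yl)phenyl]propyl benzoate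
Product: 21 (2S)-3-(benzoyloxy)-2-hydroxy-2-[2-methoxy-4-(methoxymethoxy)-3-(3-methylbut-2-en-1-yl)phenyl]propanoic acid, via hydroxy aldehyde 20 (not isolated)
Conditions: TEMPO (0.2 equiv), PhI(OAc)2 (2.5 equiv), MeCN/H2O (1:1), rt
Reagents that add atoms: water, O
Why: oxoammonium-mediated oxidation of the primary alcohol to the aldehyde and of its hydrate to the acid leaves the tertiary alcohol, benzoate, prenyl alkene and MOM ether alone, and the slightly acidic medium suppresses benzoyl migration between the two arms, which would erode enantiomeric purity.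

Step 11
Reactants: 21 (2S)-3-(benzoyloxy)-2-hydroxy-2-[2-methoxy-4-(methoxymethoxy)-3-(3-methylbut-2-en-1-yl)phenyl]propanoic acid
Product: 22 methyl (2S)-3-(benzoyloxy)-2-hydroxy-2-[2-methoxy-4-(methoxymethoxy)-3-(3-methylbut-2-en-1-yl)phenyl]propanoate
Conditions: MeI (1.5 equiv), KHCO3 (1.5 equiv), DMF, rt
Reagents that add atoms: iodomethane, CI
Why: SN2 O-alkylation of the carboxylate under bicarbonate, which is too weak a base to alkylate the tertiary alcohol or to move the benzoate.

Step 12
Reactants: 22 methyl (2S)-3-(benzoyloxy)-2-hydroxy-2-[2-methoxy-4-(methoxymethoxy)-3-(3-methylbut-2-en-1-yl)phenyl]propanoate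
Product: 23 methyl (2S)-3-(benzoyloxy)-2-(methoxymethoxy)-2-[2-methoxy-4-(methoxymethoxy)-3-(3-methylbut-2-en-1-yl)phenyl]propanoate
Conditions: MOMCl (5 equiv), i-Pr2NEt (8 equiv), ClCH2CH2Cl, 50 °C
Reagents that add atoms: chloromethyl methyl ether (MOMCl), COCCl
Why: alkoxymethylation of the hindered tertiary α-hydroxy ester with excess reagent and amine base at raised temperature gives an acetal that neither migrates nor responds to fluoride.

Step 13
Reactants: 23 methyl (2S)-3-(benzoyloxy)-2-(methoxymethoxy)-2-[2-methoxy-4-(methoxymethoxy)-3-(3-methylbut-2-en-1-yl)phenyl]propanoate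
Product: 24 methyl (2S)-3-hydroxy-2-(methoxymethoxy)-2-[2-methoxy-4-(methoxymethoxy)-3-(3-methylbut-2-en-1-yl)phenyl]propanoate
Conditions: K2CO3 (0.2 equiv), MeOH, 0 °C to rt
Reagents that add atoms: none
Why: methanolysis (transesterification) of the benzoate, with degenerate exchange at the methyl ester, under short, cold, protic conditions that keep retro-aldol loss of formaldehyde in check.

Step 14
Reactants: 24 methyl (2S)-3-hydroxy-2-(methoxymethoxy)-2-[2-methoxy-4-(methoxymethoxy)-3-(3-methylbut-2-en-1-yl)phenyl]propanoate; 9 5-methoxy-3-(methoxymethoxy)-2-(trimethylsilyl)phenyl trifluoromethanesulfonate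
Product: 28 (3S)-7-methoxy-3,5-bis(methoxymethoxy)-3-[2-methoxy-4-(methoxymethoxy)-3-(3-methylbut-2-en-1-yl)phenyl]chroman-4-one, via sodium alkoxide 25 (not isolated), via aryne 26 (not isolated), via aryl anion 27 (not isolated)
Conditions: NaH (1.05 equiv), THF, 0 °C, 10 min; then KF (3.5 equiv), 18-crown-6 (3.5 equiv), 9 (1.6 equiv, slow addition), THF, 0 °C to rt; aq. NH4Cl
Reagents that add atoms: none
Why: Proposed new method: fluoride attacks the silicon of 9 and loss of triflate gives aryne 26; the preformed alkoxide 25 adds to the aryne carbon remote from the OMOM group, so that the charge develops on the carbon flanked by the OMOM oxygen (future C4a), and this aryl anion 27 adds to the methyl ester and expels methoxide to give the ketone. The closest known reaction type is the fluoride-induced annulation of 2-(trimethylsilyl)aryl triflates with salicylate esters to xanthones, extended here from a phenoxide to an aliphatic alkoxide. Ring C is closed by 6-exo-trig attack of the aryl anion on the ester carbonyl. No stereocentre is formed, and the quaternary centre (future C3), which has no acidic hydrogen and none of whose bonds is made or broken, is carried through unchanged. The step needs regioselective addition to the unsymmetrical aryne, secured by the inductive and bond-angle effect of the alkoxy group next to the triple bond, and acyl capture in preference to protonation of the aryl anion, secured by complete deprotonation of the alcohol beforehand, an aprotic ether solvent and the absence of enolisable hydrogens in the ester.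

Step 15
Reactants: 28 (3S)-7-methoxy-3,5-bis(methoxymethoxy)-3-[2-methoxy-4-(methoxymethoxy)-3-(3-methylbut-2-en-1-yl)phenyl]chroman-4-one
Product: 29 (3S)-3,5-dihydroxy-3-[4-hydroxy-2-methoxy-3-(3-methylbut-2-en-1-yl)phenyl]-7-methoxychroman-4-one
Conditions: 3 M aq. HCl/MeOH (1:5), 45 °C
Reagents that add atoms: none
Why: acid-catalysed transacetalisation to methanol removes the two aryl MOM ethers and the tertiary MOM ether without breaking the C3–O bond, so the (3S) configuration is retained, and the moderate temperature is chosen to avoid cyclisation of the prenyl group onto the 4'-hydroxyl.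

Compound list
1 | 5-methoxyresorcinol | COc1cc(O)cc(O)c1 | starting material
2 | 3-methoxy-5-(methoxymethoxy)phenol | COCOc1cc(O)cc(OC)c1 | intermediate
3 | 3-methoxy-5-(methoxymethoxy)phenyl N-isopropylcarbamate | COCOc1cc(OC)cc(OC(=O)NC(C)C)c1 | intermediate
4 | 3-methoxy-5-(methoxymethoxy)phenyl N-(tert-butyldimethylsilyl)-N-isopropylcarbamate | COCOc1cc(OC)cc(OC(=O)N(C(C)C)[Si](C)(C)C(C)(C)C)c1 | intermediate (not isolated)
5 | 2-lithio derivative of 4 (lithium between the carbamate and OMOM oxygens) | COCOc1cc(OC)cc(OC(=O)N(C(C)C)[Si](C)(C)C(C)(C)C)c1[Li] | intermediate (not isolated)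
6 | 5-methoxy-3-(methoxymethoxy)-2-(trimethylsilyl)phenyl N-(tert-butyldimethylsilyl)-N-isopropylcarbamate | COCOc1cc(OC)cc(OC(=O)N(C(C)C)[Si](C)(C)C(C)(C)C)c1[Si](C)(C)C | intermediate (not isolated)
7 | 5-methoxy-3-(methoxymethoxy)-2-(trimethylsilyl)phenyl N-isopropylcarbamate | COCOc1cc(OC)cc(OC(=O)NC(C)C)c1[Si](C)(C)C | intermediate
8 | 5-methoxy-3-(methoxymethoxy)-2-(trimethylsilyl)phenol | COCOc1cc(OC)cc(O)c1[Si](C)(C)C | intermediate (not isolated)
9 | 5-methoxy-3-(methoxymethoxy)-2-(trimethylsilyl)phenyl trifluoromethanesulfonate | COc1cc(OCOC)c([Si](C)(C)C)c(OS(=O)(=O)C(F)(F)F)c1 | intermediate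
10 | 4-bromo-3-methoxyphenol | COc1cc(O)ccc1Br | starting material
11 | 1-bromo-2-methoxy-4-(methoxymethoxy)benzene | COCOc1ccc(Br)c(OC)c1 | intermediate
12 | 2,2-dimethyl-1,3-dioxan-5-one | CC1(C)OCC(=O)CO1 | starting material
13 | [2-methoxy-4-(methoxymethoxy)phenyl]lithium | COCOc1ccc([Li])c(OC)c1 | intermediate (not isolated)
14 | 5-[2-methoxy-4-(methoxymethoxy)phenyl]-2,2-dimethyl-1,3-dioxan-5-ol | COCOc1ccc(C2(O)COC(C)(C)OC2)c(OC)c1 | intermediate
15 | prenyl bromide (1-bromo-3-methylbut-2-ene) | CC(C)=CCBr | starting material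
16 | dilithio derivative of 14 (lithium alkoxide, ring lithium between OMe and OMOM) | COCOc1ccc(C2(O[Li])COC(C)(C)OC2)c(OC)c1[Li] | intermediate (not isolated)
17 | 5-[2-methoxy-4-(methoxymethoxy)-3-(3-methylbut-2-en-1-yl)phenyl]-2,2-dimethyl-1,3-dioxan-5-ol | COCOc1ccc(C2(O)COC(C)(C)OC2)c(OC)c1CC=C(C)C | intermediate
18 | 2-[2-methoxy-4-(methoxymethoxy)-3-(3-methylbut-2-en-1-yl)phenyl]propane-1,2,3-triol (achiral) | COCOc1ccc(C(O)(CO)CO)c(OC)c1CC=C(C)C | intermediate
19 | (2R)-2,3-dihydroxy-2-[2-methoxy-4-(methoxymethoxy)-3-(3-methylbut-2-en-1-yl)phenyl]propyl benzoate | OC[C@@](O)(COC(=O)c1ccccc1)c1ccc(OCOC)c(CC=C(C)C)c1OC | intermediate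
20 | (2S)-2-hydroxy-2-[2-methoxy-4-(methoxymethoxy)-3-(3-methylbut-2-en-1-yl)phenyl]-3-oxopropyl benzoate | O=C[C@@](O)(COC(=O)c1ccccc1)c1ccc(OCOC)c(CC=C(C)C)c1OC | intermediate (not isolated)
21 | (2S)-3-(benzoyloxy)-2-hydroxy-2-[2-methoxy-4-(methoxymethoxy)-3-(3-methylbut-2-en-1-yl)phenyl]propanoic acid | OC(=O)[C@@](O)(COC(=O)c1ccccc1)c1ccc(OCOC)c(CC=C(C)C)c1OC | intermediate
22 | methyl (2S)-3-(benzoyloxy)-2-hydroxy-2-[2-methoxy-4-(methoxymethoxy)-3-(3-methylbut-2-en-1-yl)phenyl]propanoate | COC(=O)[C@@](O)(COC(=O)c1ccccc1)c1ccc(OCOC)c(CC=C(C)C)c1OC | intermediate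
23 | methyl (2S)-3-(benzoyloxy)-2-(methoxymethoxy)-2-[2-methoxy-4-(methoxymethoxy)-3-(3-methylbut-2-en-1-yl)phenyl]propanoate | COC(=O)[C@@](OCOC)(COC(=O)c1ccccc1)c1ccc(OCOC)c(CC=C(C)C)c1OC | intermediate
24 | methyl (2S)-3-hydroxy-2-(methoxymethoxy)-2-[2-methoxy-4-(methoxymethoxy)-3-(3-methylbut-2-en-1-yl)phenyl]propanoate | COC(=O)[C@@](OCOC)(CO)c1ccc(OCOC)c(CC=C(C)C)c1OC | intermediate
25 | sodium alkoxide of 24 | COC(=O)[C@@](OCOC)(C[O-])c1ccc(OCOC)c(CC=C(C)C)c1OC.[Na+] | intermediate (not isolated)
26 | 5-methoxy-3-(methoxymethoxy)benzyne | COC1=CC#CC(OCOC)=C1 | intermediate (not isolated)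
27 | methyl (2S)-3-[5-methoxy-3-(methoxymethoxy)-2-sodiophenoxy]-2-(methoxymethoxy)-2-[2-methoxy-4-(methoxymethoxy)-3-(3-methylbut-2-en-1-yl)phenyl]propanoate (aryl anion) | COC(=O)[C@@](OCOC)(COc1cc(OC)cc(OCOC)c1[Na])c1ccc(OCOC)c(CC=C(C)C)c1OC | intermediate (not isolated)
28 | (3S)-7-methoxy-3,5-bis(methoxymethoxy)-3-[2-methoxy-4-(methoxymethoxy)-3-(3-methylbut-2-en-1-yl)phenyl]chroman-4-one | COc1cc(OCOC)c2c(c1)OC[C@@](OCOC)(c1ccc(OCOC)c(CC=C(C)C)c1OC)C2=O | intermediate
29 | (3S)-3,5-dihydroxy-3-[4-hydroxy-2-methoxy-3-(3-methylbut-2-en-1-yl)phenyl]-7-methoxychroman-4-one | COc1cc(O)c2c(c1)OC[C@@](O)(c1ccc(O)c(CC=C(C)C)c1OC)C2=O | target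

Total step count: 15 (steps 1–4 make the aryne precursor, steps 5–13 the hydroxy ester, steps 14–15 join and deprotect).
Longest linear sequence: 11 steps (steps 5–15, from 10).

Steps most likely to fail

Step 14 (aryne annulation). The alkoxide may lose formaldehyde by retro-aldol cleavage before it meets the aryne. The aryl anion may be protonated before it reaches the ester, which stops the sequence at simple O-arylation. The alkoxide may also be consumed by silyl or triflyl transfer from the aryne precursor. The fallback uses known chemistry, sets out from 3 and 24 and comes back at 28. The aryllithium 5, generated as in step 3, is quenched with I2 in place of TMSCl to give 2-iodo-5-methoxy-3-(methoxymethoxy)phenyl N-(tert-butyldimethylsilyl)-N-isopropylcarbamate F1, which loses its N-silyl group on NaHSO4 work-up to give 2-iodo-5-methoxy-3-(methoxymethoxy)phenyl N-isopropylcarbamate F2. Et2NH/DBU in MeCN at 40 °C then frees 2-iodo-5-methoxy-3-(methoxymethoxy)phenol F3. Mitsunobu etherification of 24 with F3 (DIAD, PPh3, toluene, 60 °C) gives methyl (2S)-3-[2-iodo-5-methoxy-3-(methoxymethoxy)phenoxy]-2-(methoxymethoxy)-2-[2-methoxy-4-(methoxymethoxy)-3-(3-methylbut-2-en-1-yl)phenyl]propanoate F4. Iodine–lithium exchange (n-BuLi, THF, −100 °C) and intramolecular acylation of the aryllithium by the methyl ester (Parham cyclisation) should then give 28. The O1–C8a and C4–C4a bonds are thus made in two separate, precedented operations.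

Step 9 (desymmetrising benzoylation). The ortho-disubstituted aryl group may spoil the discrimination between the two enantiotopic hydroxymethyl arms, and benzoyl migration between the arms under the basic conditions would lower the enantiomeric purity further. The fallback replaces desymmetrisation by resolution, sets out from 18 and comes back at 21. Triol 18 is monobenzoylated without a chiral catalyst (BzCl, 2,4,6-collidine, CH2Cl2, −40 °C) to racemic 2,3-dihydroxy-2-[2-methoxy-4-(methoxymethoxy)-3-(3-methylbut-2-en-1-yl)phenyl]propyl benzoate F5. Oxidation as in step 10 passes through the racemic hydroxy aldehyde F6 to the racemic 3-(benzoyloxy)-2-hydroxy-2-arylpropanoic acid F7. The acid is resolved by fractional crystallisation of its salt with 1-phenylethylamine, giving the (S)-acid as its 1-phenylethylammonium salt F8; the amine antipode is chosen by trial, both being commercial. Acidification returns acid 21.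

Step 3 (carbamate-directed silylation). Lithiation may occur on the methoxy-flanked side of the carbamate instead of the MOM-flanked side, or the carbamoyl group may migrate to carbon on warming, so that silicon ends up in the wrong place or not at all. The fallback makes the lithiation site unambiguous by symmetry, sets out from 1 and comes back at 9. Diol 1 is converted with Et2NCOCl and K2CO3 in MeCN into 5-methoxy-1,3-phenylene bis(N,N-diethylcarbamate) F9. s-BuLi/TMEDA in THF at −78 °C metalates the position between the two carbamates to give the 2-lithio bis-carbamate F10, and TMSCl gives 5-methoxy-2-(trimethylsilyl)-1,3-phenylene bis(N,N-diethylcarbamate) F11. LiAlH4 in THF cleaves both carbamates to 5-methoxy-2-(trimethylsilyl)benzene-1,3-diol F12. Tf2O (1 equiv) and pyridine in CH2Cl2 at −78 °C give, as the statistical mono-product, 3-hydroxy-5-methoxy-2-(trimethylsilyl)phenyl trifluoromethanesulfonate F13. MOMCl and i-Pr2NEt at 0 °C, kept cold to avoid base-induced silyl migration, give 9.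

Further compounds
F1 | step 14 | 2-iodo-5-methoxy-3-(methoxymethoxy)phenyl N-(tert-butyldimethylsilyl)-N-isopropylcarbamate | COCOc1cc(OC)cc(OC(=O)N(C(C)C)[Si](C)(C)C(C)(C)C)c1I
F2 | step 14 | 2-iodo-5-methoxy-3-(methoxymethoxy)phenyl N-isopropylcarbamate | COCOc1cc(OC)cc(OC(=O)NC(C)C)c1I
F3 | step 14 | 2-iodo-5-methoxy-3-(methoxymethoxy)phenol | COCOc1cc(OC)cc(O)c1I
F4 | step 14 | methyl (2S)-3-[2-iodo-5-methoxy-3-(methoxymethoxy)phenoxy]-2-(methoxymethoxy)-2-[2-methoxy-4-(methoxymethoxy)-3-(3-methylbut-2-en-1-yl)phenyl]propanoate | COC(=O)[C@@](OCOC)(COc1cc(OC)cc(OCOC)c1I)c1ccc(OCOC)c(CC=C(C)C)c1OC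
F5 | step 9 | racemic 2,3-dihydroxy-2-[2-methoxy-4-(methoxymethoxy)-3-(3-methylbut-2-en-1-yl)phenyl]propyl benzoate | OCC(O)(COC(=O)c1ccccc1)c1ccc(OCOC)c(CC=C(C)C)c1OC
F6 | step 9 | racemic 2-hydroxy-2-[2-methoxy-4-(methoxymethoxy)-3-(3-methylbut-2-en-1-yl)phenyl]-3-oxopropyl benzoate | O=CC(O)(COC(=O)c1ccccc1)c1ccc(OCOC)c(CC=C(C)C)c1OC
F7 | step 9 | racemic 3-(benzoyloxy)-2-hydroxy-2-[2-methoxy-4-(methoxymethoxy)-3-(3-methylbut-2-en-1-yl)phenyl]propanoic acid | OC(=O)C(O)(COC(=O)c1ccccc1)c1ccc(OCOC)c(CC=C(C)C)c1OC
F8 | step 9 | 1-phenylethylammonium (2S)-3-(benzoyloxy)-2-hydroxy-2-[2-methoxy-4-(methoxymethoxy)-3-(3-methylbut-2-en-1-yl)phenyl]propanoate (configuration of the single amine enantiomer not encoded in the SMILES) | [O-]C(=O)[C@@](O)(COC(=O)c1ccccc1)c1ccc(OCOC)c(CC=C(C)C)c1OC.CC([NH3+])c1ccccc1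
F9 | step 3 | 5-methoxy-1,3-phenylene bis(N,N-diethylcarbamate) | CCN(CC)C(=O)Oc1cc(OC)cc(OC(=O)N(CC)CC)c1
F10 | step 3 | 2-lithio-5-methoxy-1,3-phenylene bis(N,N-diethylcarbamate) | CCN(CC)C(=O)Oc1cc(OC)cc(OC(=O)N(CC)CC)c1[Li]
F11 | step 3 | 5-methoxy-2-(trimethylsilyl)-1,3-phenylene bis(N,N-diethylcarbamate) | CCN(CC)C(=O)Oc1cc(OC)cc(OC(=O)N(CC)CC)c1[Si](C)(C)C
F12 | step 3 | 5-methoxy-2-(trimethylsilyl)benzene-1,3-diol | COc1cc(O)c([Si](C)(C)C)c(O)c1
F13 | step 3 | 3-hydroxy-5-methoxy-2-(trimethylsilyl)phenyl trifluoromethanesulfonate | COc1cc(O)c([Si](C)(C)C)c(OS(=O)(=O)C(F)(F)F)c1
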